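Gas that reaches the solution after the starting material has decayed is a leftover that makes no target, so this flask is reckoned by the gas that arrives in time.

starting material 0.050 M; gas phase 12 mM (held); protic impurity 0.0500 M; time 8.0 s

    gas phase ⇌ dissolved gas, rate k1*(csat - [dissolved gas]) (k1 = 1.16 /s, csat = 12 mM)
    starting material + dissolved gas → target (k2 = 201 /M/s)
    starting material → side product (k3 = 3.56 /s)
    dissolved gas + target ⇌ idle adduct, settled at all times (K4 = 47.6 /M)
    dissolved gas + protic impurity → quenched reagent (k5 = 0.759 /M/s)
    dissolved gas + target → over-reaction product (k6 = 8.89 /M/s)

- what is said of target includes idle adduct
- at the start none of the gas is dissolved
- run time (flask): 8.0 s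

- amount of target and idle adduct together at 8.0 s, in percent of the starting material charged
- concentration of dissolved gas in solution at 8.0 s, in percent of saturation

The reckoning here climbs a ladder of times. On the lowest rung, dissolved gas meeting the charged starting material has a half-life of 0.069 s, shorter than the 0.19 s in which starting material halves by the side reaction. Early on, therefore, arriving gas is caught sooner than the starting material decays. The half-time of transfer, 0.598 s, is longer still, so inflow stays close to its full rate during that early stretch.

Now compare two rates at the start. Gas enters at 0.0139 M/s, and starting material leaves for side product at 0.178 M/s. Their ratio, 7.82%, is the gas ration G, the part of the charge that gas entering during one mean life of the starting material can turn into target. The ratio drifts upward as starting material falls, but later gas meets less of it, so this reckoning takes G as the target made.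

On the next rung, the solution fills. Counting its drain through protic impurity, with constant d = 0.0380 /s, far smaller than the transfer coefficient, the dissolved gas in percent of saturation, sat, comes to

sat ≈ 1.16 /s / (1.16 /s + d) = 96.8%.

On the top rung, target erodes; y stands for target and idle adduct together, in percent of the charge. With the gas taken at saturation, the adduct balance leaves part of the target free, giving a pseudo-first-order constant e = 0.0679 /s, whose mean life exceeds the run:

y ≈ G · exp(−e · 8.0 s) = 4.54%.

The forecast gives y = 5.9% and sat = 95.5%, on the ground that “most of the starting material goes to side product within about a second”. Its y is higher than this reckoning's, and its sat lower.

The flask gives y = 5.20% and sat = 96.1%. Over-reaction product stands at 3.00% at 8.00 s, so target, idle adduct counted, and over-reaction product together hold 8.20%, a little more than G, 7.82%.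

G contains no term for protic impurity, so for the neighbour charged with 0.085 M of it this reckoning again gives G = 7.82% and y = 4.54%. That neighbour gives y = 5.21%, with target, idle adduct counted, and over-reaction product together at 8.18%.

The numbers stand for no real mixture; the run is a simulation.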